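**Plan**

- Cuts, in retrosynthetic order: the C15 ester C–O bond (acid 26 plus (R)-glycidyl acetate 28); the C1=C10/C5–H array, traced back by a reductive allylic transposition to a 1-oxygenated Δ5 octalin; then C7–C8 and C9–C10 of ring B together.
- Enabling feature: ring B (C5–C10) holds the vicinal pair C8 (H, CH3-17) and C9 (quaternary: C20, C11 chain) with C17 cis to C11, bounded by C7 and the ring-fusion carbon C10 of ring A. With the alkene at C5=C6 and C20 as CHO, this is the Diels–Alder imprint of an (E)-2-alkylbut-2-enal on the 2-vinylcyclohexene unit C10=C5–C6=C7.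
- Forward order: ring A diene 7 and enal 15 (carrying the whole C11–C16 chain) are joined in the cycloaddition that closes ring B; CHO becomes CH3; the C1 oxygen moves the alkene and is lost; the glyceride is attached last.
- Stereochemistry: C13 and glycerol C2 come from the chiral pool; C8/C9 from enal geometry plus chiral catalyst; C1 and C10 of the adduct form as mixtures and converge on one enone; C5 from a CBS-set C1 carbinol, relayed by Mitsunobu inversion and suprafacial retro-ene hydrogen transfer.

Key step: step 9

Numbering: halimane numbering is used for all bicyclic compounds (ring A = C1–C5, C10; ring B = C5–C10; C18/C19 on C4, C17 on C8, C20 on C9, chain C11–C15 on C9 with C16 on C13).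

Assumption: from the usual formyl C–H···O pre-transition-state model, the (S)-prolinol-derived oxazaborolidinium is taken to shield the Cα-Si face of enal 15; if the sense proves opposite, its enantiomer is used with no other change.

**Route**

Step 1
Reactants: 1 3-ethoxycyclohex-2-en-1-one
Product: 3 3-ethoxy-6,6-dimethylcyclohex-2-en-1-one, via 3-ethoxy-6-methylcyclohex-2-en-1-one 2 (not isolated)
Conditions: LDA, THF, −78 °C; MeI, −78 → 0 °C; recool, LDA; MeI, −78 °C → rt
Reagents that add atoms: iodomethane (CI)
Why: Kinetic α'-deprotonation of the vinylogous ester and SN2 methylation, run twice at the same carbon, should install the gem-dimethyl group (enolate alkylation).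

Step 2
Reactants: 3 3-ethoxy-6,6-dimethylcyclohex-2-en-1-one
Product: 5 4,4-dimethyl-3-vinylcyclohex-2-en-1-one, via tertiary allylic alcohol 4 (not isolated)
Conditions: vinylMgBr, THF, 0 °C → rt; then 1 M HCl, rt
Reagents that add atoms: vinylmagnesium bromide (C=C[Mg]Br); water (O)
Why: 1,2-Addition to the vinylogous ester carbonyl, then acid hydrolysis of the enol ether with loss of water, transposes the enone (Stork–Danheiser sequence) and places the vinyl group next to the gem-dimethyl carbon.

Step 3
Reactants: 5 4,4-dimethyl-3-vinylcyclohex-2-en-1-one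
Product: 6 rac-4,4-dimethyl-3-vinylcyclohex-2-en-1-ol
Conditions: NaBH4, CeCl3·7H2O, MeOH, 0 °C
Reagents that add atoms: none
Why: Luche reduction should give clean 1,2-reduction of the cross-conjugated dienone; the carbinol centre is made racemic on purpose because it is erased in step 12.

Step 4
Reactants: 6 rac-4,4-dimethyl-3-vinylcyclohex-2-en-1-ol
Product: 7 rac-tert-butyl[(4,4-dimethyl-3-vinylcyclohex-2-en-1-yl)oxy]dimethylsilane
Conditions: TBSCl, imidazole, DMF, rt
Reagents that add atoms: tert-butyldimethylsilyl chloride (CC(C)(C)[Si](C)(C)Cl)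
Why: Standard silylation masks the hydroxyl so that it cannot bind the Lewis acid of step 9.

Step 5
Reactants: 8 (E)-but-2-enal
Product: 10 (Z)-2-bromobut-2-enal, via 2,3-dibromobutanal 9 (not isolated)
Conditions: Br2, CH2Cl2, −10 °C; then Et3N, 0 °C → rt
Reagents that add atoms: bromine (BrBr)
Why: Bromine addition followed by base-induced loss of HBr from the acidic α-position should give the more stable Z isomer (CHO trans to CH3).

Step 6
Reactants: 11 (R)-5-methoxy-3-methyl-5-oxopentanoic acid (methyl hydrogen (R)-3-methylglutarate)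
Product: 12 methyl (R)-5-hydroxy-3-methylpentanoate
Conditions: BH3·SMe2, THF, −10 °C → rt; MeOH quench; used crude
Reagents that add atoms: none
Why: Borane reduces the free acid much faster than the methyl ester (chemoselective reduction); the stereocentre is not touched.

Step 7
Reactants: 12 methyl (R)-5-hydroxy-3-methylpentanoate
Product: 13 methyl (S)-5-iodo-3-methylpentanoate
Conditions: I2, PPh3, imidazole, CH2Cl2, 0 °C → rt
Reagents that add atoms: iodine (II)
Why: Appel-type iodination proceeds by SN2 at the primary carbon and forestalls lactonisation of 12; the descriptor changes only through CIP priority.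

Step 8
Reactants: 13 methyl (S)-5-iodo-3-methylpentanoate; 10 (Z)-2-bromobut-2-enal
Product: 15 methyl (3R,6E)-6-formyl-3-methyloct-6-enoate, via alkylzinc iodide 14 (not isolated)
Conditions: Zn dust (TMSCl/1,2-dibromoethane-activated), LiCl, THF, 40 °C; then 10, PdCl2(dppf) (3 mol %, divalent palladium precatalyst), THF, rt
Reagents that add atoms: none
Why: Zinc insertion tolerates the ester, and Negishi sp3–sp2 coupling at the vinyl bromide should proceed with retention, giving the E enal (C17 methyl cis to the new chain), which is also the thermodynamic isomer.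

Step 9
Reactants: 7 rac-tert-butyl[(4,4-dimethyl-3-vinylcyclohex-2-en-1-yl)oxy]dimethylsilane; 15 methyl (3R,6E)-6-formyl-3-methyloct-6-enoate
Product: 16 methyl (8R,9S,13R)-1-(tert-butyldimethylsilyloxy)-20-oxohalim-5-en-15-oate (all four C1/C10 stereoisomers)
Conditions: oxazaborolidinium triflimide (20 mol %) from (S)-3,3-diphenyl-1-(o-tolyl)tetrahydro-1H,3H-pyrrolo[1,2-c][1,3,2]oxazaborole (C24H24BNO) and HN(SO2CF3)2, CH2Cl2, −78 → −20 °C
Reagents that add atoms: none
Why: The N-protonated oxazaborolidine binds the formyl group of 15, lowers its LUMO and holds the enal s-trans, and s-cis diene 7 adds in a concerted, asynchronous normal-demand [4+2] cycloaddition in which C7–C8 bonding leads C9–C10 bonding; the closest known reaction type is the oxazaborolidinium-catalysed enantioselective Diels–Alder reaction of 2-substituted enals of the tiglic aldehyde class with 1-vinylcyclohexenes. Ring B (C5–C10) is closed by this intermolecular suprafacial–suprafacial [4+2] mode, ring A being carried in the diene. The relative configuration at C8 and C9 follows from the E geometry of 15 (C17 cis to the C11 chain, trans to the C20 formyl group), and the absolute configuration from the catalyst, which should leave only the Cα-Re face open. The step needs "ortho" regioselectivity (C9 to C10), which the larger HOMO coefficient and free access at the unsubstituted terminus C7 should secure by pairing C7 with the β-carbon C8; it also needs an s-cis diene, which the C4 gem-dimethyl group favours by destabilising the s-trans rotamer. It needs no control at C1 or C10: both enantiomers of 7 and both endo and exo modes give members of 16 with the same C8/C9 configuration, and all are funnelled into the single enone 21 in step 12.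

Step 10
Reactants: 16 methyl (8R,9S,13R)-1-(tert-butyldimethylsilyloxy)-20-oxohalim-5-en-15-oate
Product: 18 methyl (8R,9R,13R)-1-(tert-butyldimethylsilyloxy)halim-5-en-15-oate (C1/C10 mixture), via tosylhydrazone 17 (not isolated)
Conditions: TsNHNH2, EtOH, 50 °C; concentrate; catecholborane, CHCl3, 0 °C; then NaOAc·3H2O, reflux
Reagents that add atoms: none
Why: Hydride reduction of the tosylhydrazone, sulfinate loss and extrusion of N2 from the alkyl diazene (Caglioti-type deoxygenation) should turn the neopentyl CHO into the C20 methyl under conditions that spare ester, silyl ether and alkene.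

Step 11
Reactants: 18 methyl (8R,9R,13R)-1-(tert-butyldimethylsilyloxy)halim-5-en-15-oate
Product: 19 methyl (8R,9R,13R)-1-hydroxyhalim-5-en-15-oate (C1/C10 mixture)
Conditions: TBAF, THF, rt
Reagents that add atoms: none
Why: Fluoride cleaves the Si–O bond selectively; the methyl ester is stable.

Step 12
Reactants: 19 methyl (8R,9R,13R)-1-hydroxyhalim-5-en-15-oate
Product: 21 methyl (8R,9R,13R)-1-oxohalim-5(10)-en-15-oate, via β,γ-unsaturated ketone 20 (not isolated)
Conditions: DMP, NaHCO3, CH2Cl2, 0 °C → rt; then DBU, CH2Cl2, rt
Reagents that add atoms: none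
Why: Dess–Martin oxidation erases the C1 centre, and base-mediated conjugation through the dienolate (C10–H is α to the ketone and allylic) moves the alkene to C5(10) and erases C10, so all isomers should converge on one tetrasubstituted enone.

Step 13
Reactants: 21 methyl (8R,9R,13R)-1-oxohalim-5(10)-en-15-oate
Product: 22 methyl (1R,8R,9R,13R)-1-hydroxyhalim-5(10)-en-15-oate
Conditions: (S)-1-methyl-3,3-diphenyltetrahydro-1H,3H-pyrrolo[1,2-c][1,3,2]oxazaborole (C18H20BNO, 0.5 equiv), catecholborane, toluene, −78 °C
Reagents that add atoms: none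
Why: In this CBS reduction the fully substituted alkenyl carbon C10 acts as the large group and C2H2 as the small one, so the (S)-oxazaborolidine should give the (1R) carbinol by reagent control, with 1,2-selectivity and without touching the ester.

Step 14
Reactants: 22 methyl (1R,8R,9R,13R)-1-hydroxyhalim-5(10)-en-15-oate
Product: 25 methyl (5S,8R,9R,13R)-halim-1(10)-en-15-oate, via N-alkyl sulfonylhydrazine 23 (not isolated), via allylic diazene 24 (not isolated)
Conditions: 2-nitrobenzenesulfonylhydrazide, PPh3, DEAD, THF, −30 °C; then rt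
Reagents that add atoms: none
Why: Mitsunobu displacement inverts C1, loss of 2-nitrobenzenesulfinic acid gives the allylic diazene, and its suprafacial retro-ene reaction (loss of N2) places hydrogen on C5 on the face that carried nitrogen while the alkene moves to C1=C10, so the C1 configuration from step 13 is translated into (5S).

Step 15
Reactants: 25 methyl (5S,8R,9R,13R)-halim-1(10)-en-15-oate
Product: 26 (5S,8R,9R,13R)-halim-1(10)-en-15-oic acid
Conditions: LiOH, THF/MeOH/H2O, rt; then 1 M HCl
Reagents that add atoms: lithium hydroxide ([Li+].[OH-])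
Why: Saponification of the unhindered methyl ester; C13 is β to the carboxyl group and cannot epimerise.

Step 16
Reactants: 27 (S)-glycidol
Product: 28 (R)-glycidyl acetate
Conditions: Ac2O, Et3N, DMAP (cat.), CH2Cl2, 0 °C
Reagents that add atoms: acetic anhydride (CC(=O)OC(C)=O)
Why: O-Acetylation of the primary alcohol leaves the epoxide and its stereocentre untouched (the descriptor changes only through CIP priority).

Step 17
Reactants: 26 (5S,8R,9R,13R)-halim-1(10)-en-15-oic acid; 28 (R)-glycidyl acetate
Product: 29 (2S)-3-acetoxy-2-hydroxypropyl (5S,8R,9R,13R)-halim-1(10)-en-15-oate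
Conditions: [(R,R)-N,N'-bis(3,5-di-tert-butylsalicylidene)-1,2-cyclohexanediaminato]cobalt (C36H52CoN2O2, divalent cobalt, 5 mol %, oxidised in the flask by air to the trivalent cobalt carboxylate), iPr2NEt, TBME, rt, under air
Reagents that add atoms: none
Why: Cobalt salen-catalysed addition of the carboxylic acid to the terminal epoxide should occur at the CH2 carbon only (the (R,R) complex is expected to be the matched one), so the stereocentre is untouched and the 1,3-diacylglycerol with free secondary hydroxyl forms at room temperature.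

**Compound list**

1 | 3-ethoxycyclohex-2-en-1-one | CCOC1=CC(=O)CCC1 | starting material
2 | 3-ethoxy-6-methylcyclohex-2-en-1-one (racemic) | CCOC1=CC(=O)C(C)CC1 | intermediate (not isolated)
3 | 3-ethoxy-6,6-dimethylcyclohex-2-en-1-one | CCOC1=CC(=O)C(C)(C)CC1 | intermediate
4 | 3-ethoxy-6,6-dimethyl-1-vinylcyclohex-2-en-1-ol (racemic, as its magnesium alkoxide) | CCOC1=CC(O)(C=C)C(C)(C)CC1 | intermediate (not isolated)
5 | 4,4-dimethyl-3-vinylcyclohex-2-en-1-one | C=CC1=CC(=O)CCC1(C)C | intermediate
6 | rac-4,4-dimethyl-3-vinylcyclohex-2-en-1-ol | C=CC1=CC(O)CCC1(C)C | intermediate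
7 | rac-tert-butyl[(4,4-dimethyl-3-vinylcyclohex-2-en-1-yl)oxy]dimethylsilane | C=CC1=CC(O[Si](C)(C)C(C)(C)C)CCC1(C)C | intermediate
8 | (E)-but-2-enal (crotonaldehyde) | C/C=C/C=O | starting material
9 | 2,3-dibromobutanal (diastereomer mixture) | CC(Br)C(Br)C=O | intermediate (not isolated)
10 | (Z)-2-bromobut-2-enal | C/C=C(\Br)C=O | intermediate
11 | (R)-5-methoxy-3-methyl-5-oxopentanoic acid | COC(=O)C[C@H](C)CC(=O)O | starting material
12 | methyl (R)-5-hydroxy-3-methylpentanoate | COC(=O)C[C@H](C)CCO | intermediate
13 | methyl (S)-5-iodo-3-methylpentanoate | COC(=O)C[C@H](C)CCI | intermediate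
14 | [(3S)-5-methoxy-3-methyl-5-oxopentyl]zinc iodide | COC(=O)C[C@H](C)CC[Zn]I | intermediate (not isolated)
15 | methyl (3R,6E)-6-formyl-3-methyloct-6-enoate | COC(=O)C[C@H](C)CC/C(C=O)=C\C | intermediate
16 | methyl (8R,9S,13R)-1-(tert-butyldimethylsilyloxy)-20-oxohalim-5-en-15-oate, C1 and C10 unspecified (mixture) | COC(=O)C[C@H](C)CC[C@@]1(C=O)C2C(O[Si](C)(C)C(C)(C)C)CCC(C)(C)C2=CC[C@H]1C | intermediate
17 | 20-(4-methylbenzenesulfonylhydrazone) of 16 | COC(=O)C[C@H](C)CC[C@@]1(C=NNS(=O)(=O)c2ccc(C)cc2)C3C(O[Si](C)(C)C(C)(C)C)CCC(C)(C)C3=CC[C@H]1C | intermediate (not isolated)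
18 | methyl (8R,9R,13R)-1-(tert-butyldimethylsilyloxy)halim-5-en-15-oate, C1 and C10 unspecified | COC(=O)C[C@H](C)CC[C@@]1(C)C2C(O[Si](C)(C)C(C)(C)C)CCC(C)(C)C2=CC[C@H]1C | intermediate
19 | methyl (8R,9R,13R)-1-hydroxyhalim-5-en-15-oate, C1 and C10 unspecified | COC(=O)C[C@H](C)CC[C@@]1(C)C2C(O)CCC(C)(C)C2=CC[C@H]1C | intermediate
20 | methyl (8R,9R,13R)-1-oxohalim-5-en-15-oate, C10 unspecified | COC(=O)C[C@H](C)CC[C@@]1(C)C2C(=O)CCC(C)(C)C2=CC[C@H]1C | intermediate (not isolated)
21 | methyl (8R,9R,13R)-1-oxohalim-5(10)-en-15-oate | COC(=O)C[C@H](C)CC[C@@]1(C)C2=C(C(C)(C)CCC2=O)CC[C@H]1C | intermediate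
22 | methyl (1R,8R,9R,13R)-1-hydroxyhalim-5(10)-en-15-oate | COC(=O)C[C@H](C)CC[C@@]1(C)C2=C(C(C)(C)CC[C@H]2O)CC[C@H]1C | intermediate
23 | methyl (1S,8R,9R,13R)-1-[1-(2-nitrophenylsulfonyl)hydrazinyl]halim-5(10)-en-15-oate | COC(=O)C[C@H](C)CC[C@@]1(C)C2=C(C(C)(C)CC[C@@H]2N(N)S(=O)(=O)c3ccccc3[N+](=O)[O-])CC[C@H]1C | intermediate (not isolated)
24 | methyl (1S,8R,9R,13R)-1-diazenylhalim-5(10)-en-15-oate | COC(=O)C[C@H](C)CC[C@@]1(C)C2=C(C(C)(C)CC[C@@H]2N=N)CC[C@H]1C | intermediate (not isolated)
25 | methyl (5S,8R,9R,13R)-halim-1(10)-en-15-oate | COC(=O)C[C@H](C)CC[C@@]1(C)C2=CCCC(C)(C)[C@@H]2CC[C@H]1C | intermediate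
26 | (5S,8R,9R,13R)-halim-1(10)-en-15-oic acid | OC(=O)C[C@H](C)CC[C@@]1(C)C2=CCCC(C)(C)[C@@H]2CC[C@H]1C | intermediate
27 | (S)-glycidol | OC[C@H]1CO1 | starting material
28 | (R)-glycidyl acetate | CC(=O)OC[C@H]1CO1 | intermediate
29 | (2S)-3-acetoxy-2-hydroxypropyl (5S,8R,9R,13R)-halim-1(10)-en-15-oate | CC(=O)OC[C@H](O)COC(=O)C[C@H](C)CC[C@@]1(C)C2=CCCC(C)(C)[C@@H]2CC[C@H]1C | target

**Step count and risks**

Total steps: 17. Longest linear sequence: 12 (steps 1–4, 9–15, 17).

Steps most likely to fail:

1. Step 9. The cycloaddition may stall at the hindered C10 terminus, the cationic Lewis acid may ionise the allylic silyl ether, facial control over the enal may erode, or one enantiomer of racemic 7 may react much more slowly than the other so that part of 15 stays unconsumed. Fallback (substrate control in place of catalyst control): dienone 5 is reduced with the (R)-configured oxazaborolidine (C18H20BNO) and catecholborane to (S)-4,4-dimethyl-3-vinylcyclohex-2-en-1-ol F1, which is silylated to the (S)-silyl ether F2. F2 is combined with 15 under Me2AlCl in CH2Cl2 at −78 °C. On the assumption of formyl-endo addition anti to the silyloxy group, the C1 centre should then dictate the C8/C9 configuration, and the adduct rejoins the route at 16 as its (1S) members.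

2. Step 14. The Mitsunobu displacement at the hindered C1 carbinol may stall or divert to elimination, so that no diazene forms. Fallback (hydride delivery to a hydrazone in place of SN2 inversion): enone 21 is condensed with TsNHNH2 to the tosylhydrazone F3, which is reduced with catecholborane and then treated with NaOAc·3H2O. Hydride entry at C1 from the β face would give the same allylic diazene 24 and, after retro-ene loss of N2, ester 25; here C5 rests on substrate control and would need to be checked.

3. Step 17. Opening of the epoxide may be slow or may occur in part at the internal carbon, and acyl groups may migrate or exchange. Fallback (protected glycerol in place of epoxide opening): acid 26 is esterified (EDC·HCl, DMAP) with (R)-solketal (CC1(C)OC[C@@H](CO)O1) to the acetonide ester F4. The acetonide is cleaved with 80 % aqueous AcOH at 40 °C to the (2S)-2,3-dihydroxypropyl ester F5. Primary-selective acetylation (AcCl, 2,4,6-collidine, CH2Cl2, −78 °C) then gives 29.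

**Further compounds**

F1 | step 9 | (S)-4,4-dimethyl-3-vinylcyclohex-2-en-1-ol | C=CC1=C[C@@H](O)CCC1(C)C
F2 | step 9 | (S)-tert-butyl[(4,4-dimethyl-3-vinylcyclohex-2-en-1-yl)oxy]dimethylsilane | C=CC1=C[C@@H](O[Si](C)(C)C(C)(C)C)CCC1(C)C
F3 | step 14 | methyl (8R,9R,13R)-1-(4-methylbenzenesulfonylhydrazono)halim-5(10)-en-15-oate | COC(=O)C[C@H](C)CC[C@@]1(C)C2=C(C(C)(C)CCC2=NNS(=O)(=O)c3ccc(C)cc3)CC[C@H]1C
F4 | step 17 | [(4S)-2,2-dimethyl-1,3-dioxolan-4-yl]methyl (5S,8R,9R,13R)-halim-1(10)-en-15-oate | CC1(C)OC[C@@H](COC(=O)C[C@H](C)CC[C@@]2(C)C3=CCCC(C)(C)[C@@H]3CC[C@H]2C)O1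
F5 | step 17 | (2S)-2,3-dihydroxypropyl (5S,8R,9R,13R)-halim-1(10)-en-15-oate | OC[C@H](O)COC(=O)C[C@H](C)CC[C@@]1(C)C2=CCCC(C)(C)[C@@H]2CC[C@H]1C
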